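**Strategy.** Ring C of the flavanone is cut across O1–C2 and C3–C4. The O1–C8a–C4a–C4 array at the ring A/ring C fusion is treated as an ortho-quinone methide heterodiene carrying a methoxy group on the future C4, and the C2–C3 edge bearing the trimethoxyphenyl ring is the 2π partner, a styrene. One chiral-acid-catalysed inverse-demand oxa-[4+2] cycloaddition forms both bonds, closes the dihydropyran ring and sets C2 (S), leaving C4 at the ketone oxidation level as a benzylic methyl ether. The precursor is commercial 2-hydroxy-4,6-dimethoxybenzaldehyde, converted in the flask into its dimethyl acetal and then the cationic heterodiene. A single DDQ oxidation then unveils the C4 ketone.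

Key step: step 1

Assumption: the sense of induction of the chiral acid cannot be predicted for this new substrate pairing; the route is written for the catalyst antipode that gives mainly the 2S series, as judged from the first run.

**Step 1**
Reactants: 1 2-hydroxy-4,6-dimethoxybenzaldehyde; 2 5-ethenyl-1,2,3-trimethoxybenzene; 3 trimethyl orthoformate
Product: 6 (2S,4S)-4,5,7-trimethoxy-2-(3,4,5-trimethoxyphenyl)chroman, via dimethyl acetal 4 (not isolated), via oxocarbenium heterodiene 5 (not isolated)
Conditions: 2 (2 equiv), 3 (1.2 equiv), 3,3'-bis(2,4,6-triisopropylphenyl)-BINOL N-triflylphosphoramide (5 mol %, enantiomer chosen for the 2S configuration), 5 Å MS, toluene, −20 °C; Et3N quench, Et3N-deactivated SiO2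
Reagents that add atoms: trimethyl orthoformate (compound 3), COC(OC)OC
Why: Proposed new method: the chiral acid catalyses acetal exchange between 1 and 3 to give 4 and then ionises 4, with loss of methanol, to the aryl-stabilised oxocarbenium ion 5 (an O-protonated α-methoxy ortho-quinone methide) that stays hydrogen-bonded through its phenolic OH to the chiral N-triflylphosphoramidate anion; C3–C4 is formed first, by attack of the alkene CH2 of 2 on the cationic carbon, and O1–C2 follows when the phenolic oxygen traps the incipient benzylic cation, so the overall event is an asynchronous inverse-demand oxa-[4+2] cycloaddition. The closest known reaction types are the achiral acid-promoted three-component synthesis of 4-alkoxy-2-arylchromans from salicylaldehydes, orthoformates and styrenes, and chiral Brønsted acid catalysed cycloadditions of ortho-quinone methides or salicylaldehyde-acetal-derived oxocarbenium ions with vinyl ethers, enamides or tethered alkenes; enantiocontrol with a simple styrene that offers no hydrogen-bonding handle is the unproven part. Ring C (O1, C2, C3, C4, C4a, C8a) is closed by the cycloaddition itself through a half-chair six-membered transition state in which C3–C4 bonding runs ahead of O1–C2 bonding. C2 is set by the catalyst, whose anion shields one face of the bound heterodiene so that the styrene presents the face leading to 2S, while C4 follows from the endo-type arrangement that places the aryl and methoxy groups cis and is in any case erased in step 2. The step needs regioselectivity, secured by the polarisation of the styrene (nucleophilic CH2, cation-stabilising aryl-bearing carbon) matched to the acetal-carbon electrophile, and enantiofacial selectivity at C2, for which the ortho OH of 5 anchors the chiral anion next to the forming O1–C2 bond. Excess 2, only a slight excess of 3, sieves that take up methanol, low temperature and an amine quench are meant to favour alkene capture of 5 over Friedel–Crafts attack by the electron-rich ring A of 4 or 6, cationic oligomerisation of 2 and re-ionisation of 6 at C4.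

**Step 2**
Reactants: 6 (2S,4S)-4,5,7-trimethoxy-2-(3,4,5-trimethoxyphenyl)chroman
Product: 8 (2S)-5,7-dimethoxy-2-(3,4,5-trimethoxyphenyl)chroman-4-one, via methyl hemiketal 7 (not isolated)
Conditions: DDQ (1.2 equiv), CH2Cl2/pH 7 phosphate buffer (10:1), 0 °C → rt
Reagents that add atoms: water, O
Why: This is the DDQ oxidative cleavage of an electron-rich benzylic ether (the reaction type used to remove p-methoxybenzyl ethers): hydride abstraction from C4 is strongly favoured by the ortho/para oxygen substituents of ring A, water adds to give hemiketal 7, which collapses to ketone 8 with loss of methanol, so any C4 epimer converges while the less hydridic C2–H and the C2 (S) centre should stay untouched under these near-neutral, base-free conditions.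

**Compound list**
1 | 2-hydroxy-4,6-dimethoxybenzaldehyde | COc1cc(O)c(C=O)c(OC)c1 | starting material
2 | 5-ethenyl-1,2,3-trimethoxybenzene (3,4,5-trimethoxystyrene) | C=Cc1cc(OC)c(OC)c(OC)c1 | starting material
3 | trimethyl orthoformate | COC(OC)OC | starting material
4 | 2-(dimethoxymethyl)-3,5-dimethoxyphenol | COC(OC)c1c(O)cc(OC)cc1OC | intermediate (not isolated)
5 | (2-hydroxy-4,6-dimethoxyphenyl)methylidene(methyl)oxonium (O-protonated α-methoxy ortho-quinone methide, ion-paired with the catalyst anion) | C[O+]=Cc1c(O)cc(OC)cc1OC | intermediate (not isolated)
6 | (2S,4S)-4,5,7-trimethoxy-2-(3,4,5-trimethoxyphenyl)chroman (2,4-cis) | COc1cc(OC)c2c(c1)O[C@H](c1cc(OC)c(OC)c(OC)c1)C[C@@H]2OC | intermediate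
7 | (2S)-4-hydroxy-4,5,7-trimethoxy-2-(3,4,5-trimethoxyphenyl)chroman (methyl hemiketal, C4 undefined) | COc1cc(OC)c2c(c1)O[C@H](c1cc(OC)c(OC)c(OC)c1)CC2(O)OC | intermediate (not isolated)
8 | (2S)-5,7-dimethoxy-2-(3,4,5-trimethoxyphenyl)chroman-4-one | COc1cc(OC)c2c(c1)O[C@H](c1cc(OC)c(OC)c(OC)c1)CC2=O | target

Total step count: 2
Longest linear sequence: 2

**Steps most likely to fail** (the route has only two steps, so both are ranked and there is no third)

1. Step 1. The process at risk is enantiofacial discrimination of the unfunctionalised styrene by the ion pair; slow intermolecular capture could also let cationic side reactions dominate. Fallback (known chemistry, racemic cycloaddition plus late kinetic resolution): setting out from 1, 2 and 3, the three-component cycloaddition is run with an achiral acid (p-TsOH 10 mol %, toluene, 0 °C → rt) to give racemic 4,5,7-trimethoxy-2-(3,4,5-trimethoxyphenyl)chroman F1. DDQ in CH2Cl2/pH 7 buffer, as in step 2, then gives racemic 5,7-dimethoxy-2-(3,4,5-trimethoxyphenyl)chroman-4-one F2. Kinetic resolution of F2 by asymmetric transfer hydrogenation with [Cp*RhCl((R,R)-TsDPEN)] (trivalent rhodium; HCO2H/Et3N, EtOAc, rt, stopped near half conversion) is expected to reduce the 2R ketone. The argument is by analogy with aryl ketone transfer hydrogenation: the (R,R)-complex should deliver the 4R alcohol, and the favoured cis-forming hydride approach pairs 4R with 2R. The reduced product is (2R,4R)-5,7-dimethoxy-2-(3,4,5-trimethoxyphenyl)chroman-4-ol F3, and the unreacted 2S ketone is 8, where the route is rejoined after chromatographic separation. The (S,S)-complex is used if the sense proves opposite.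

2. Step 2. The process at risk is hydride abstraction that is not confined to C4: attack at the C2–H, or further dehydrogenation of the ketone across C2–C3, would cost material or the C2 stereocentre. Fallback (solvolysis then alcohol oxidation in place of hydride abstraction): setting out from 6, the C4 methyl ether is solvolysed (PPTS, THF/H2O, rt → 40 °C), with a large excess of water to intercept the 2,4,6-trioxygenated benzylic cation. This gives (2S)-5,7-dimethoxy-2-(3,4,5-trimethoxyphenyl)chroman-4-ol F4 as a C4 epimer mixture. Dess–Martin periodinane with NaHCO3 in CH2Cl2 at rt then oxidises both epimers to 8, where the route is rejoined.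

**Further compounds**
F1 | step 1 | racemic 4,5,7-trimethoxy-2-(3,4,5-trimethoxyphenyl)chroman (2,4-cis expected as major, no absolute configuration) | COc1cc(OC)c2c(c1)OC(c1cc(OC)c(OC)c(OC)c1)CC2OC
F2 | step 1 | racemic 5,7-dimethoxy-2-(3,4,5-trimethoxyphenyl)chroman-4-one | COc1cc(OC)c2c(c1)OC(c1cc(OC)c(OC)c(OC)c1)CC2=O
F3 | step 1 | (2R,4R)-5,7-dimethoxy-2-(3,4,5-trimethoxyphenyl)chroman-4-ol | COc1cc(OC)c2c(c1)O[C@@H](c1cc(OC)c(OC)c(OC)c1)C[C@H]2O
F4 | step 2 | (2S)-5,7-dimethoxy-2-(3,4,5-trimethoxyphenyl)chroman-4-ol (C4 epimers) | COc1cc(OC)c2c(c1)O[C@H](c1cc(OC)c(OC)c(OC)c1)CC2O
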